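**Remarks on the chemistry (assumptions)**
- Ring A of the target carries an n-undecyl group next to the carboxyl. An acyl donor made from an orsellinate (6-methyl) would give the wrong ester, so the acid partner is built from the same 5-undecylresorcinol that feeds the enzymatic step.
- 3,5-Bis(benzyloxy)benzaldehyde and decyltriphenylphosphonium bromide are taken as catalogue compounds. With them the precursor needs two steps and no boron tribromide demethylation.
- A CYP102A1 variant of the required site and enantioselectivity is assumed to be found by screening before scale-up.
- Configuration check: at C4 the priorities are O > C5 arm > C3 arm > H, and the target ester, carbinol 6 and ether 7 are all (R).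

## Structural features

The target is an ester of two 5-alkylresorcinol units. The acyl part is 2,4-dihydroxy-6-undecylbenzoic acid (ring A, with the n-undecyl chain ortho to the carboxyl). The alcohol part is undecan-4-ol whose C11 is bonded to C5 of a second resorcinol (ring B). The two benzene rings are isolated and are linked only through the ester oxygen and the seven methylene groups C5 to C11 of the undecanol chain. The single stereocentre is C4 of that chain, (R); it has no stereogenic or functional neighbour, and its two carbon arms (n-propyl and the heptamethylene chain ending in ring B) are identical over the first three atoms. The fragile groups are the four free phenols of two electron-rich rings, which are prone to oxidation and C-alkylation. The ester, flanked on ring A by the undecyl chain and a hydrogen-bonded hydroxyl, is hard to form but robust once made, and the carbinol C–O bond is not benzylic and tolerates hydrogenolysis. The real difficulty is placing one oxygen with defined configuration on one methylene out of ten in an unfunctionalised chain, where no reagent-based asymmetric method separates propyl from a longer n-alkyl group; the hindered esterification is a second, smaller problem. The key step exploits two facts: the alcohol half without its hydroxyl and the acyl half without its carboxyl are the same compound, and in it the carbon to be oxidised (C4, the third methylene from the methyl terminus) belongs to a chain anchored at its far end by a polar head (ring B with its two hydroxyls), the substrate pattern of subterminal fatty-acid hydroxylases.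

## Logic of the disconnections

**14 to 13.** The four phenolic O–H bonds are traced back to four O–benzyl bonds. The phenols must be masked while the carbinol is acylated, and benzyl leaves under neutral hydrogenolysis that touches neither the secondary alkyl ester nor the C4–O bond. One operation then uncovers all four phenols. The demand is that nothing else in 13 is hydrogenolysable, which holds because C4 is seven carbons from ring B.

**13 to 7 and 11 (through 12).** The acyl C–O bond of the ester is cut. It is the only heteroatom link between the halves and divides the molecule into two pieces of similar size, with the stereocentre confined to 7. The forward step must acylate at oxygen, so that C4 is retained, and must overcome the hindrance of a carbonyl with two ortho substituents; hence activation as 12 and nucleophilic catalysis.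

**7 to 6.** The two phenolic O–benzyl bonds of ring B are cut. The enzyme needs the free phenols as polar anchor and the acylation needs them masked. The gain is that 6 is the direct product of the key step. The forward alkylation must distinguish phenol from secondary alcohol, which a carbonate base does by acidity.

**6 to 5.** The C4–O bond is cut. This removes the only stereocentre and the only functional group of the chain in one stroke and reveals 5, whose chain needs no assembly around a carbinol and no chiral building block. The demand is severe: one methylene of ten and one of its two hydrogens must be selected, which only an enzyme pocket that holds the head group and fixes the chain register can do.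

**11 to 10 to 8 to 5.** The carboxyl is traced to the aldehyde oxidation level, the ring C1–CHO bond is cut, and the benzyl ethers are removed. This is possible because 5 is the decarboxylated form of the acyl half and its ring accepts a one-carbon electrophile para to one oxygen and ortho to the other. Both halves then come from one intermediate and no second aromatic starting material is needed. The forward steps must substitute at the carbon next to the chain, not between the two oxygens, and must oxidise without harming benzyl ethers.

**5 to 4 to 1 and 2 (through 3).** The bond between the benzylic and the next chain carbon is cut as a C=C bond, and the alkene and both benzyl ethers are removed in the same hydrogenation. Both partners are purchasable, 5 is reached in two steps, and alkene geometry is irrelevant.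

## Other disconnections considered

**Alternative 1:** The cut lies wholly in ring A: the ring C6–alkyl bond and the ring C1–carboxyl bond are both removed. This leads back to the aryne A2 (3,5-bis(benzyloxy)benzyne), its source A1 (1,5-bis(benzyloxy)-2-bromo-3-fluorobenzene) and the Grignard reagent A3 (undecylmagnesium bromide).
- Forward key step: halogen–magnesium exchange on A1 and loss of fluoride would release A2. A3 would add at the aryne carbon remote from the flanking benzyloxy group, so that the new aryl–magnesium bond sits next to the inductively withdrawing oxygen. Carboxylation in the same flask would give A4 (2,4-bis(benzyloxy)-6-undecylbenzoic acid), the same acid as 11.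
- In favour: two adjacent carbon substituents are installed in one operation. The regiochemistry is fixed by the halogen positions and the inductive effect of the ether, so on regiocontrol this is the better way to the acid than the electrophilic formylation of step 6.
- Against: it serves only the half without a stereocentre. A1 is not a catalogue compound and needs its own regiocontrolled halogenation sequence. A primary alkyl Grignard reagent can also reduce an aryne by hydride transfer, and the product arylmagnesium can add to a second aryne.
- Comparison: structurally it could replace only steps 5 to 7, three routine steps from an intermediate already in hand. Mechanistically it is polar chemistry of known type and less risky than the enzymatic step, but it does not remove that risk because the carbinol still has to be made. In step count it is at best equal, and it gives up drawing both halves from 5.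

**Alternative 2:** The cut removes the ester acyl C–O bond together with the C1–C6 bond of ring A, so ring A does not exist until the last carbon–carbon bond is made. The precursors are alcohol 7 and the diketo-dioxinone A5 (6-(2,4-dioxopentadecyl)-2,2-dimethyl-4H-1,3-dioxin-4-one).
- Forward key step: heating A5 with 7 would fragment the dioxinone ring to the acylketene A6 (3,5,7-trioxooctadec-1-en-1-one). The carbinol oxygen of 7 would capture it to give the triketo ester A7. Base and then acid would close A7 by aldol condensation of C2 onto the C7 ketone, dehydration and enolisation, giving the resorcylate A8. Hydrogenolysis of the two ring B benzyl ethers would give 14.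
- In favour: the ester bond forms by addition to an unhindered ketene before any ortho substituent exists, which avoids the hindered acyl substitution of step 8; on this point it is better. Ring A is born with free phenols, so two fewer benzyl ethers are carried.
- Against: A5 is a sensitive β,δ-diketo dioxinone needing about three to four steps from a dioxinone dienolate. Polyketo chains of this kind can close to pyranones instead of the benzene ring. The valuable alcohol 7 is spent in the least forgiving step. The stereocentre is not created here.
- Comparison: structurally it replaces steps 5 to 8 only and could be combined with the enzymatic step. Mechanistically it uses known reaction types with more sensitive intermediates but a less hindered bond-forming event. Step economy is roughly equal (A5 plus one flask against four steps), with the chosen plan starting its acid branch from 5, which is already made.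

**Alternative 3:** The cut is the C6–C7 bond of the undecane chain, formed last between two redox-active N-(acyloxy)phthalimide esters. A9 carries the stereocentre already acylated by the ring A acid; A10 is the ester of the 6-arylhexanoic acid.
- Forward key step: at the cathode, with NiCl2·6H2O, a terpyridine ligand and a sacrificial magnesium anode, both esters would be reduced and decarboxylate, and nickel would join the two primary alkyl fragments to A11, which is identical with 13. Hydrogenolysis would finish.
- In favour: the stereocentre sits in a seven-carbon γ-oxygenated acid available from the lactone A12 ((R)-5-propyloxolan-2-one). Its γ-keto ester precursor can be reduced enantioselectively by established methods because the ester group differentiates the two sides of the ketone. On how the configuration is secured, this alternative is better founded than the chosen plan.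
- Against: both partners are unactivated primary alkyl groups of like reactivity, so cross-coupling competes statistically with both homodimers and one partner must be used in excess. A9 needs the same hindered acylation as step 8, on a 4-hydroxy acid derivative that tends to relactonise. Two acids must be made and activated.
- Comparison: structurally the chain is assembled from three pieces instead of being taken intact. Mechanistically it is radical/organonickel coupling of known type against enzymatic C–H oxidation, and on paper it is equally compatible with benzyl ethers and the aryl ester. In step economy it needs about a dozen operations against nine, with no intermediate shared between the halves.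

Key step: step 3

## Route

Step 1
Reactants: 1 3,5-bis(benzyloxy)benzaldehyde; 2 decyltriphenylphosphonium bromide
Product: 4 1,3-bis(benzyloxy)-5-(undec-1-en-1-yl)benzene (Z/E mixture), via decylidenetriphenylphosphorane 3 (not isolated)
Conditions: 2, KOtBu, THF, 0 °C; then 1, 0 °C → rt
Reagents that add atoms: none
Why: Wittig olefination: the non-stabilised ylide 3 adds to the aromatic aldehyde and the oxaphosphetane collapses to the alkene and triphenylphosphine oxide; the Z/E ratio does not matter because the double bond is saturated in step 2.

Step 2
Reactants: 4 1,3-bis(benzyloxy)-5-(undec-1-en-1-yl)benzene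
Product: 5 5-undecylresorcinol (5-undecylbenzene-1,3-diol)
Conditions: H2 (1–3 atm), 10% Pd/C, EtOAc–EtOH, rt
Reagents that add atoms: none
Why: Heterogeneous catalytic hydrogenation saturates the styrenyl double bond and hydrogenolyses both aryl benzyl ethers in one operation, which replaces a separate ether cleavage with a boron halide; the resorcinol ring is not reduced at room temperature.

Step 3
Reactants: 5 5-undecylresorcinol
Product: 6 (R)-11-(3,5-dihydroxyphenyl)undecan-4-ol (5-[(8R)-8-hydroxyundecyl]benzene-1,3-diol)
Conditions: CYP102A1 (P450 BM3) variant chosen by screening (clarified lysate), NADP+ (cat.), D-glucose, glucose dehydrogenase, catalase, air, KH2PO4/K2HPO4 buffer pH 7.5, 2–5% DMSO, 25 °C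
Reagents that add atoms: dioxygen, O=O
Why: Proposed new method: the substrate is expected to enter the hydrophobic channel chain-first with the two phenolic hydroxyls held by the polar residues at the channel mouth (arginine 47 and tyrosine 51 in the parent enzyme), in the way a fatty-acid carboxylate is held, which places the last carbons of the chain over the heme. Electrons from NADPH pass through the fused reductase domain to the ferric (trivalent iron) heme, dioxygen is bound and cleaved, and the resulting ferryl porphyrin radical cation (tetravalent iron-oxo) abstracts the pro-R hydrogen atom from C4; the carbon radical recombines with the iron-bound hydroxyl by oxygen rebound before it can invert, so the C–O bond forms with retention and the carbinol is (R). The closest known reaction type is the hydroxylation of C12 to C16 fatty acids at the three subterminal carbons by CYP102A1 and its variants, which favours (R)-alcohols; its extension to a neutral 5-alkylresorcinol is the untested part. No ring is closed. The new stereocentre is under pure catalyst control, because the substrate has no element that distinguishes the two C4 hydrogens or the propyl arm from the heptamethylene arm. The step needs site selectivity for C4 over C2, C3, the benzylic C11 and the aromatic ring, and it needs pro-R selectivity; anchoring of the resorcinol head fixes the register of the chain, and a variant from focused libraries at the residues lining the heme pocket (positions 78, 82, 87, 188, 328) and at the mouth (47, 51) has to be selected by screening for a single-position outcome. Glucose dehydrogenase regenerates NADPH, catalase removes hydrogen peroxide from uncoupled turnover, and the reaction is stopped before the alcohol is oxidised further to the ketone.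

Step 4
Reactants: 6 (R)-11-(3,5-dihydroxyphenyl)undecan-4-ol
Product: 7 (R)-11-[3,5-bis(benzyloxy)phenyl]undecan-4-ol
Conditions: BnBr (2.2 equiv), K2CO3, acetone, reflux
Reagents that add atoms: benzyl bromide, BrCc1ccccc1
Why: Williamson ether synthesis: K2CO3 deprotonates only the phenols and not the far less acidic secondary alcohol, so benzylation is confined to the ring oxygens; the stereocentre is not involved.

Step 5
Reactants: 5 5-undecylresorcinol
Product: 8 1,3-bis(benzyloxy)-5-undecylbenzene
Conditions: BnBr (2.2 equiv), K2CO3, DMF, 60 °C
Reagents that add atoms: benzyl bromide, BrCc1ccccc1
Why: Williamson ether synthesis on both phenols; the benzyl ethers make the ring compatible with the formylation and oxidation that follow and leave with the others in step 9.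

Step 6
Reactants: 8 1,3-bis(benzyloxy)-5-undecylbenzene
Product: 10 2,4-bis(benzyloxy)-6-undecylbenzaldehyde, via aryl dimethyliminium chloride 9 (not isolated)
Conditions: POCl3, DMF, 0 → 60 °C; then ice-water, rt
Reagents that add atoms: N,N-dimethylformamide, CN(C)C=O (formyl carbon); water, O (carbonyl oxygen on hydrolysis of 9); phosphoryl chloride, O=P(Cl)(Cl)Cl (chloride counter-ion of 9 only)
Why: Vilsmeier–Haack formylation: the chloroiminium electrophile from DMF and POCl3 attacks the ring carbon that is para to one benzyloxy group and ortho to the other, the position between the two ether oxygens being the more shielded one, and the iminium salt 9 is hydrolysed on work-up.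

Step 7
Reactants: 10 2,4-bis(benzyloxy)-6-undecylbenzaldehyde
Product: 11 2,4-bis(benzyloxy)-6-undecylbenzoic acid
Conditions: NaClO2, NaH2PO4, 2-methylbut-2-ene, t-BuOH–THF–H2O, 0 °C → rt
Reagents that add atoms: sodium chlorite, [Na+].[O-]Cl=O
Why: Pinnick oxidation: chlorous acid adds to the aldehyde and fragments to the carboxylic acid; 2-methylbut-2-ene scavenges the hypochlorous acid that would otherwise chlorinate the electron-rich ring, and benzyl ethers are inert.

Step 8
Reactants: 11 2,4-bis(benzyloxy)-6-undecylbenzoic acid; 7 (R)-11-[3,5-bis(benzyloxy)phenyl]undecan-4-ol
Product: 13 (R)-11-[3,5-bis(benzyloxy)phenyl]undecan-4-yl 2,4-bis(benzyloxy)-6-undecylbenzoate, via 2,4-bis(benzyloxy)-6-undecylbenzoyl chloride 12 (not isolated)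
Conditions: (COCl)2, DMF (cat.), CH2Cl2, 0 °C → rt, evaporate; then 7, Et3N, DMAP (cat.), CH2Cl2, 0 → 40 °C
Reagents that add atoms: oxalyl chloride, O=C(Cl)C(=O)Cl (chlorine of 12 only; none of its atoms remain in 13)
Why: Acyl chloride formation through the chloroiminium species from oxalyl chloride and DMF, then DMAP-catalysed acylation of the secondary alcohol through the acylpyridinium ion; reaction takes place at oxygen, so the C4–O bond and the (R) configuration are untouched, and aroyl chlorides with two ortho substituents are known to acylate alcohols under such conditions.

Step 9
Reactants: 13 (R)-11-[3,5-bis(benzyloxy)phenyl]undecan-4-yl 2,4-bis(benzyloxy)-6-undecylbenzoate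
Product: 14 (R)-11-(3,5-dihydroxyphenyl)undecan-4-yl 2,4-dihydroxy-6-undecylbenzoate (target)
Conditions: H2 (1 atm), 10% Pd/C, EtOAc–MeOH, rt
Reagents that add atoms: none
Why: Hydrogenolysis of four aryl benzyl ethers over palladium; the ester is a secondary alkyl benzoate whose alkyl C–O bond is not benzylic and the stereocentre carries no activating group, so both survive.

## Compound list

1 | 3,5-bis(benzyloxy)benzaldehyde | O=Cc1cc(OCc2ccccc2)cc(OCc2ccccc2)c1 | starting material
2 | decyltriphenylphosphonium bromide | CCCCCCCCCC[P+](c1ccccc1)(c1ccccc1)c1ccccc1.[Br-] | starting material
3 | decylidenetriphenylphosphorane | CCCCCCCCCC=P(c1ccccc1)(c1ccccc1)c1ccccc1 | intermediate (not isolated)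
4 | 1,3-bis(benzyloxy)-5-(undec-1-en-1-yl)benzene (Z/E mixture, Z drawn) | CCCCCCCCC/C=C\c1cc(OCc2ccccc2)cc(OCc2ccccc2)c1 | intermediate
5 | 5-undecylresorcinol (5-undecylbenzene-1,3-diol) | CCCCCCCCCCCc1cc(O)cc(O)c1 | intermediate
6 | (R)-11-(3,5-dihydroxyphenyl)undecan-4-ol | CCC[C@@H](O)CCCCCCCc1cc(O)cc(O)c1 | intermediate
7 | (R)-11-[3,5-bis(benzyloxy)phenyl]undecan-4-ol | CCC[C@@H](O)CCCCCCCc1cc(OCc2ccccc2)cc(OCc2ccccc2)c1 | intermediate
8 | 1,3-bis(benzyloxy)-5-undecylbenzene | CCCCCCCCCCCc1cc(OCc2ccccc2)cc(OCc2ccccc2)c1 | intermediate
9 | N-{[2,4-bis(benzyloxy)-6-undecylphenyl]methylidene}-N-methylmethanaminium chloride | CCCCCCCCCCCc1cc(OCc2ccccc2)cc(OCc2ccccc2)c1C=[N+](C)C.[Cl-] | intermediate (not isolated)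
10 | 2,4-bis(benzyloxy)-6-undecylbenzaldehyde | CCCCCCCCCCCc1cc(OCc2ccccc2)cc(OCc2ccccc2)c1C=O | intermediate
11 | 2,4-bis(benzyloxy)-6-undecylbenzoic acid | CCCCCCCCCCCc1cc(OCc2ccccc2)cc(OCc2ccccc2)c1C(=O)O | intermediate
12 | 2,4-bis(benzyloxy)-6-undecylbenzoyl chloride | CCCCCCCCCCCc1cc(OCc2ccccc2)cc(OCc2ccccc2)c1C(=O)Cl | intermediate (not isolated)
13 | (R)-11-[3,5-bis(benzyloxy)phenyl]undecan-4-yl 2,4-bis(benzyloxy)-6-undecylbenzoate | CCCCCCCCCCCc1cc(OCc2ccccc2)cc(OCc2ccccc2)c1C(=O)O[C@H](CCC)CCCCCCCc1cc(OCc2ccccc2)cc(OCc2ccccc2)c1 | intermediate
14 | (R)-11-(3,5-dihydroxyphenyl)undecan-4-yl 2,4-dihydroxy-6-undecylbenzoate | CCCCCCCCCCCc1cc(O)cc(O)c1C(=O)O[C@H](CCC)CCCCCCCc1cc(O)cc(O)c1 | target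

## Step count and risk

Total steps: 9. Longest linear sequence: 7 (steps 1, 2, 5, 6, 7, 8, 9); the alcohol branch (steps 1, 2, 3, 4, 8, 9) is 6.

**Step 3 (key step, the only step beyond known chemistry).**
- What may go wrong: oxygen insertion may spread over C2, C3 and C4, giving positional isomers that are hard to separate. The neutral head group may bind weakly, leading to low turnover and uncoupled NADPH consumption. Ring or benzylic oxidation and further oxidation of the carbinol may compete. Enantioselectivity at this position may be incomplete. The parent enzyme is not selective for one subterminal carbon, and the head group differs from a carboxylate.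
- Fallback (known chemistry): it sets out from 1 and returns at 6. Wittig methylenation of 1 (methyltriphenylphosphonium bromide, KOtBu, THF) would give 1,3-bis(benzyloxy)-5-ethenylbenzene F1. Separately, copper-catalysed opening of enantiopure (R)-2-propyloxirane, a catalogue reagent, with pent-4-enylmagnesium bromide (CuBr·SMe2 cat., THF, −30 → 0 °C) at its CH2 carbon would give (R)-dec-9-en-4-ol F2 with the configuration unchanged. Olefin cross-metathesis of F1 with F2 (second-generation Grubbs catalyst, (H2IMes)(PCy3)Cl2Ru=CHPh, CH2Cl2, 40 °C) would give (R,E)-11-[3,5-bis(benzyloxy)phenyl]undec-10-en-4-ol F3. Hydrogenation over 10% Pd/C would saturate the alkene and remove both benzyl groups to give 6, which continues with step 4. The stereocentre then comes from the epoxide; the cost is four operations in place of one, while 5 is still made for the acid branch.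

**Step 8.**
- What may go wrong: acyl transfer at a carbonyl flanked by two ortho substituents may be sluggish, allowing hydrolysis of the acyl chloride on work-up or acid-promoted loss of the ortho benzyl group if the reaction has to be forced.
- Fallback: it sets out from 7 and returns at 13, and it replaces acyl substitution by substitution at the carbinol carbon with the carboxylate of 11 as nucleophile. Mitsunobu reaction of 7 with 4-nitrobenzoic acid (PPh3, DIAD, THF) would give, with inversion, (S)-11-[3,5-bis(benzyloxy)phenyl]undecan-4-yl 4-nitrobenzoate F4. Saponification (NaOH, MeOH–THF–H2O) would give (S)-11-[3,5-bis(benzyloxy)phenyl]undecan-4-ol F5. A second Mitsunobu reaction of F5 with acid 11 (PPh3, DIAD, toluene) would invert again and deliver 13 in the (R) configuration. Hindrance at the acyl carbon does not matter in this mode; the cost is two extra steps.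

**Step 6.**
- What may go wrong: some electrophilic attack at the ring position between the two benzyloxy groups, and partial cleavage of a benzyl ether by the hydrogen chloride generated at elevated temperature.
- Fallback: it sets out from 8 and returns at 11, by-passing 10 and step 7. Bromination with N-bromosuccinimide (MeCN, 0 °C), para to one ether oxygen, would give 1,5-bis(benzyloxy)-2-bromo-3-undecylbenzene F6, whose isomeric purity can be checked before going on. Bromine–lithium exchange (n-BuLi, THF, −78 °C) would give [2,4-bis(benzyloxy)-6-undecylphenyl]lithium F7, and quenching with carbon dioxide followed by dilute HCl would give 11. No hot acid is involved and the step count is unchanged.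

## Further compounds

F1 | step 3 | 1,3-bis(benzyloxy)-5-ethenylbenzene | C=Cc1cc(OCc2ccccc2)cc(OCc2ccccc2)c1
F2 | step 3 | (R)-dec-9-en-4-ol | CCC[C@@H](O)CCCCC=C
F3 | step 3 | (R,E)-11-[3,5-bis(benzyloxy)phenyl]undec-10-en-4-ol | CCC[C@@H](O)CCCCC/C=C/c1cc(OCc2ccccc2)cc(OCc2ccccc2)c1
F4 | step 8 | (S)-11-[3,5-bis(benzyloxy)phenyl]undecan-4-yl 4-nitrobenzoate | CCC[C@H](OC(=O)c1ccc(cc1)[N+](=O)[O-])CCCCCCCc1cc(OCc2ccccc2)cc(OCc2ccccc2)c1
F5 | step 8 | (S)-11-[3,5-bis(benzyloxy)phenyl]undecan-4-ol | CCC[C@H](O)CCCCCCCc1cc(OCc2ccccc2)cc(OCc2ccccc2)c1
F6 | step 6 | 1,5-bis(benzyloxy)-2-bromo-3-undecylbenzene | CCCCCCCCCCCc1cc(OCc2ccccc2)cc(OCc2ccccc2)c1Br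
F7 | step 6 | [2,4-bis(benzyloxy)-6-undecylphenyl]lithium | CCCCCCCCCCCc1cc(OCc2ccccc2)cc(OCc2ccccc2)c1[Li]
A1 | alternative 1 | 1,5-bis(benzyloxy)-2-bromo-3-fluorobenzene | Fc1cc(OCc2ccccc2)cc(OCc2ccccc2)c1Br
A2 | alternative 1 | 3,5-bis(benzyloxy)benzyne | C1#CC(OCc2ccccc2)=CC(OCc2ccccc2)=C1
A3 | alternative 1 | undecylmagnesium bromide | CCCCCCCCCCC[Mg]Br
A4 | alternative 1 | 2,4-bis(benzyloxy)-6-undecylbenzoic acid | CCCCCCCCCCCc1cc(OCc2ccccc2)cc(OCc2ccccc2)c1C(=O)O
A5 | alternative 2 | 6-(2,4-dioxopentadecyl)-2,2-dimethyl-4H-1,3-dioxin-4-one | CCCCCCCCCCCC(=O)CC(=O)CC1=CC(=O)OC(C)(C)O1
A6 | alternative 2 | 3,5,7-trioxooctadec-1-en-1-one | CCCCCCCCCCCC(=O)CC(=O)CC(=O)C=C=O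
A7 | alternative 2 | (R)-11-[3,5-bis(benzyloxy)phenyl]undecan-4-yl 3,5,7-trioxooctadecanoate | CCCCCCCCCCCC(=O)CC(=O)CC(=O)CC(=O)O[C@H](CCC)CCCCCCCc1cc(OCc2ccccc2)cc(OCc2ccccc2)c1
A8 | alternative 2 | (R)-11-[3,5-bis(benzyloxy)phenyl]undecan-4-yl 2,4-dihydroxy-6-undecylbenzoate | CCCCCCCCCCCc1cc(O)cc(O)c1C(=O)O[C@H](CCC)CCCCCCCc1cc(OCc2ccccc2)cc(OCc2ccccc2)c1
A9 | alternative 3 | 1,3-dioxoisoindolin-2-yl (R)-4-{[2,4-bis(benzyloxy)-6-undecylbenzoyl]oxy}heptanoate | CCCCCCCCCCCc1cc(OCc2ccccc2)cc(OCc2ccccc2)c1C(=O)O[C@H](CCC)CCC(=O)ON1C(=O)c2ccccc2C1=O
A10 | alternative 3 | 1,3-dioxoisoindolin-2-yl 6-[3,5-bis(benzyloxy)phenyl]hexanoate | O=C(CCCCCc1cc(OCc2ccccc2)cc(OCc2ccccc2)c1)ON1C(=O)c2ccccc2C1=O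
A11 | alternative 3 | (R)-11-[3,5-bis(benzyloxy)phenyl]undecan-4-yl 2,4-bis(benzyloxy)-6-undecylbenzoate | CCCCCCCCCCCc1cc(OCc2ccccc2)cc(OCc2ccccc2)c1C(=O)O[C@H](CCC)CCCCCCCc1cc(OCc2ccccc2)cc(OCc2ccccc2)c1
A12 | alternative 3 | (R)-5-propyloxolan-2-one | CCC[C@@H]1CCC(=O)O1
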